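(The earlier runs and the new flask come from a simulation with made-up constants; noise was put on by code.)

The amber run has 97.0% of its free monomer in chains at 2.50 min and the grey run 75.0%, so amber's larger charge reaches the greater fraction. Neither run shows how many chains began, and that number is what to watch here.

| setting | grey | amber | south-west | north-east |
|---|---|---|---|---|
| free monomer | 0.081 M | 0.29 M | 0.42 M | 0.15 M |
| initiator | 5.9 mM | 5.9 mM | 5.9 mM | 5.9 mM |
| remark | run made earlier | run made earlier |  |  |
| time |  |  | 2.5 min | 2.5 min |

- grey (time / min: monomer in chains / %, free monomer / %): 0.200: 1.0, 98.6; 0.667: 13.3, 86.8; 1.33: 38.4, 61.0; 2.00: 62.1, 38.0; 2.50: 75.0, 24.6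
- amber (time / min: monomer in chains / %, free monomer / %): 0.200: 4.5, 95.1; 0.417: 17.3, 82.6; 0.667: 36.0, 64.1; 1.33: 75.6, 23.8; 2.50: 97.0, 3.0

(each reading ± 0.3 percentage points)

- the average divides the monomer in chains by the number of chains begun, living and dead together
- candidate steps: free monomer + initiator -> living end + monomer in chains; free monomer + living end -> monomer in chains + living end; initiator -> spent initiator
- the earlier runs do not show the number of chains; that part of a forecast is a guess

- which of the two ends with the longer chains by the average number of monomer units in a chain (chains begun, living or dead) ("neither" if they lie within 10%) (south-west / north-east / neither)
- average number of monomer units in a chain (chains begun, living or dead) at the end, south-west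
- average number of monomer units in a chain (chains begun, living or dead) at the end, north-east

I count turnovers. South-west holds 71.2 free monomer per initiator charged and north-east 25.4, and I call this the turnover count. The average length is the count times the fraction in chains, divided by the share of the initiator that has begun chains (the initiator efficiency).

Now the settings. More free monomer at the same initiator raises the count in proportion, from 13.7 in grey to 49.2 in amber, and amber's fraction in chains at 2.50 min stands above grey's. More initiator at the same free monomer lowers the count in proportion, but both earlier runs hold 5.9 mM, so their readings do not show what it does to the share. A later reading adds to the fraction in chains while free monomer lasts: amber goes from 75.6% at 1.33 min to 97.0% at 2.50 min, with 3.0% free monomer left.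

Taking amber's fraction for south-west and grey's for north-east, a share of one gives me lengths of 69.1 and 19.1. I commit to south-west, whose count is 2.80 times north-east's, and I leave the share unread.

The forecast also says south-west, with 150 units (105 to 240) against 78 (55 to 125), on the ground that “slow monomer-driven initiation feeds the living ends”. Its lengths stand above mine .

South-west ends at 270 units and north-east at 151, so south-west has the longer chains.

    free monomer + initiator → living end + monomer in chains (k = 0.0163 L mol⁻¹ s⁻¹)
    free monomer + living end → monomer in chains + living end, rate k2*[living end]*[free monomer] (k = 23.6 L mol⁻¹ s⁻¹)
    initiator → spent initiator (k = 0.00310 s⁻¹)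

At 2.50 min, south-west still holds 44.8% of its initiator. Its count of 71.2, with 98.7% in chains, gives a share of 26.0% of the initiator that has begun chains. A neighbour of south-west charged with 1.1 M of free monomer has a count of 186 and reaches 459 units with 99.9% in chains, so its share is 40.6%.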